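In a closed, stirred flask a solid substrate dissolves slowly and turns into product, and I had to rank the flasks below by their product.

| setting | Wednesday's | Saturday's | ochre | red | blue | amber | green |
|---|---|---|---|---|---|---|---|
| solid substrate | 0.34 M | 2.3 M | 0.50 M | 1.5 M | 0.30 M | 0.80 M | 2.0 M |
| remark | run made earlier | run made earlier |  |  |  |  |  |
| time |  |  | 20 h | 20 h | 20 h | 20 h | 20 h |

- Wednesday's (time / h: product / %, solid substrate / %): 0.833: 0, 92.2; 1.50: 1.4, 86.5; 3.00: 1.8, 76.3; 5.00: 5.6, 64.4; 10.0: 35.3, 40.5
- Saturday's (time / h: product / %, solid substrate / %): 0.833: 0, 99.2; 2.50: 0, 95.9; 5.00: 0, 93.8; 8.00: 3.0, 92.9; 10.0: 5.6, 90.9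

(each reading ± 0.5 percentage points)

- as a solid, counted per litre of solution: solid substrate
- the numbers in the tables scatter by 0.5 percentage points (one standard deviation)
- at the start none of the solid substrate is in solution
- what has only dissolved of solid substrate counts as not reacted

- the flasks by amount of product, in percent of the solid substrate charged, highest first, at 20 h (ochre / red / blue / amber / green)
- the amount of product, in percent of the solid substrate charged of the flask you put first, at 20 h
- the amount of product, in percent of the solid substrate charged of the flask you put last, at 20 h

One thing looked wrong at first. At 10.0 h Wednesday's flask showed 35.3% product, but Saturday's, with 6.76 times the charge, showed 5.6%. So I went to common logarithms: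

logarithm of the ratio of percentages (Wednesday's over Saturday's) = 0.800

logarithm of the ratio of charges (Saturday's over Wednesday's) = 0.830

The two nearly cancel, so percent times charge barely moved: 0.120 M on Wednesday and 0.129 M on Saturday, 0.124 M on average.

Late in Wednesday's run product gained 0.0202 M/h while the solid lost 0.0163 M/h, so product was outrunning the solid and draining the solution. I therefore treated dissolving as the rate-limiting step from 10.0 h on, and took its rate into a solution that product keeps draining as equal to the early supply read from Wednesday's first reading, 0.0318 M/h:

product at 20 h = 0.124 M + 0.0318 M/h × 10.0 h = 0.443 M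

This is the molar yield, the product in moles per litre at 20 h, which I took as the same for each charge while solid lasts. Dividing by charge gave me 22.1% for green, 29.5% for red, 55.3% for amber and 88.6% for ochre. Blue's 0.30 M is less than that yield, so I put blue at its whole charge, 100%.

The forecast gave blue > ochre > amber > red > green, with 96% (85% to 100%) first and 22% (17% to 28%) last, since “percent falls with charge”. Its top stood below mine.

The flasks gave blue > ochre > amber > red > green, with 99.9% first and 22.3% last.

    starting material + product → 2 product (k = 7.61 × 10⁻⁴ /M/s)
    starting material → product (k = 1.15 × 10⁻⁵ /s)
    solid substrate ⇌ starting material, rate k3*(cs3 - [starting material]) while solid is left; crystals form when [starting material] > cs3 (solubility = 0.190 M, k = 5.13 × 10⁻⁵ /s)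

Multiplied back, green's 22.3% is 0.446 M and red's 29.7% is 0.446 M, beside my 0.443 M. The neighbour is blue's flask with 0.75 M charged instead. The same division gives 59.1%, and that flask gave 59.5%, with 41% of its charge still there, solid or dissolved.

The data are simulated on assumed constants, noise included.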